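**Retrosynthetic overview**

- Feature: in ring A the tertiary C10 carbinol is bonded to the methyl-bearing quaternary C5, and the C6=C7 alkene starts at the next carbon. This is the product pattern of a carbonyl-ene reaction between a C10 ketone and a C5=C6 alkene held across a ten-membered ring, and that ring is the oxy-Cope product of a ring-B 1,2-divinylcyclohexanol.
- Late stage (ring A decoration): C9 angelate from the C9 alcohol (Rubottom), C7 acetyl from the α-iodoenone (Stille), C8 ketone by allylic oxidation of the cis-fused Δ6-octalin-10-ol.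
- Key disconnection: C5–C10 (transannular ene) and C7–C8 ([3,3] shift) back to the cis-1,2-divinylcyclohexanol. Ring B is made first; ring A is closed by the cascade.
- Stereochemical design: the cis ring fusion needs the Z ring alkene, which only the chair with equatorial C5 vinyl and axial C10 vinyl delivers. That chair is locked by carrying the C3 oxygen as the 3α (equatorial) silyl ether; C3 is inverted after the cascade by oxidation and equatorial hydride delivery.
- Ring B: (R)-4-silyloxycyclohexenone, then the 2-methyl enone, anti methyl cuprate addition (C4), Pd vinylation of the regiodefined enolate (C5), vinyl addition (C10).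

Key step: step 6

Numbering and faces: ring A = C5–C6–C7–C8–C9–C10, ring B = C10–C1–C2–C3–C4–C5; β is the face of the C5 methyl group, α the opposite face (target: 3β-OAc, 4β-Me, 5β-Me, 10β-OH, 9α-angelate).
Assumption: (R)-4-(tert-butyldimethylsilyloxy)cyclohex-2-en-1-one is taken as a purchasable chiral building block.

**Route**

Step 1
Reactants: 1 (R)-4-(tert-butyldimethylsilyloxy)cyclohex-2-en-1-one
Product: 2 (R)-4-(tert-butyldimethylsilyloxy)-2-iodocyclohex-2-en-1-one
Conditions: I2, pyridine, CH2Cl2, 0 °C to rt
Reagents that add atoms: iodine, II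
Why: Johnson α-iodination of the enone (pyridine conjugate addition, iodination of the enolate, elimination) should place iodine on the α-carbon (future C5) without touching the silyloxy stereocentre.

Step 2
Reactants: 2 (R)-4-(tert-butyldimethylsilyloxy)-2-iodocyclohex-2-en-1-one; 3 tetramethyltin
Product: 4 (R)-4-(tert-butyldimethylsilyloxy)-2-methylcyclohex-2-en-1-one
Conditions: Pd2(dba)3 (cat.), AsPh3, CuI, NMP, 60 °C
Reagents that add atoms: tetramethyltin (3), C[Sn](C)(C)C
Why: Stille coupling of the α-iodoenone should install the future C5 methyl group; no stereocentre is involved.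

Step 3
Reactants: 4 (R)-4-(tert-butyldimethylsilyloxy)-2-methylcyclohex-2-en-1-one
Product: 6 trimethylsilyl enol ether (C5=C10; C10 OSiMe3; 5-methyl; 4β-methyl; 3α-OTBS), via lithium enolate 5 (not isolated)
Conditions: Me2CuLi (from MeLi and CuI), Et2O/THF, −78 to −40 °C; then Me3SiCl, Et3N, −78 to 0 °C
Reagents that add atoms: lithium dimethylcuprate, [Li+].C[Cu-]C; chlorotrimethylsilane, C[Si](C)(C)Cl
Why: Cuprate conjugate addition should occur anti to the γ-silyloxy group and set C4 (methyl trans to OTBS), and O-silylation fixes the enolate regiochemistry at C5=C10.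

Step 4
Reactants: 6 trimethylsilyl enol ether; 7 vinyl bromide
Product: 9 ring-B ketone (C10 ketone; C5 β-methyl/α-vinyl; 4β-methyl; 3α-OTBS), via tributylstannyl enolate 8 (not isolated)
Conditions: Bu3SnF, Pd(OAc)2 (cat.), P(t-Bu)3, toluene/THF, 70 °C, sealed tube
Reagents that add atoms: vinyl bromide (7), C=CBr
Why: Fluoride-driven silicon-to-tin exchange gives the tin enolate regiospecifically, and palladium-catalysed α-vinylation (oxidative addition, transmetalation, reductive elimination) should create quaternary C5 with the vinyl group entering anti to the adjacent C4 methyl, so that the two methyl groups end up cis.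

Step 5
Reactants: 9 ring-B ketone; 10 vinylmagnesium bromide
Product: 11 cis-1,2-divinylcyclohexanol (C10 β-OH/α-vinyl; C5 β-methyl/α-vinyl; 4β-methyl; 3α-OTBS)
Conditions: CeCl3 (anhydrous), THF, −78 °C; aq. NH4Cl
Reagents that add atoms: vinylmagnesium bromide (10), C=C[Mg]Br
Why: Organocerium 1,2-addition avoids enolisation; the ketone chair has the C3 silyloxy and C4 methyl groups equatorial and the C5 methyl axial, so the nucleophile should enter axially on the face opposite that methyl and set C10 with the new vinyl cis to the C5 vinyl.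

Step 6
Reactants: 11 cis-1,2-divinylcyclohexanol
Product: 14 cis-fused decalinol (10β-OH; 5β-methyl; 4β-methyl; 3α-OTBS; C6=C7 alkene), via dienol 12 (not isolated), via Z-cyclodecenone 13 (not isolated)
Conditions: DBU, toluene, 200 °C, sealed tube
Reagents that add atoms: none
Why: On heating, 11 should undergo a chair oxy-Cope rearrangement that joins C7 to C8 and cleaves C5–C10 to dienol 12; DBU tautomerises it to the Z-cyclodecenone 13, whose C10 carbonyl then adds to C5 in a transannular carbonyl-ene reaction with transfer of a C7 hydrogen to oxygen, so that the alkene ends at C6=C7. The closest known reaction is the thermal tandem oxy-Cope/transannular ene cascade of 1,2-divinylcyclohexanols to ring-fusion decalinols, extended here to an ene terminus that carries a methyl group. Ring A is closed by 1,6-transannular C–C bond formation within the ten-membered ring, through a twist-boat array in which C9–C8 and O···H both bridge C10 and C7, and ring B is restored as a chair. C5 and C10 are both re-formed: their cis relationship follows from the Z geometry of the C5=C6 alkene (with C4 cis to C7 the oxygen lies anti to C4 and syn to the C5 methyl, whereas an E alkene would give the trans-fused C10 epimer), and their sense relative to C3 and C4 follows from the ring-B chair that keeps the 3α-silyloxy and 4β-methyl groups equatorial, so that C10 returns to the face of C5 it left. The step therefore needs Z over E selectivity in the sigmatropic shift, and the 3α-silyloxy group secures it by locking 11 in the chair with axial C10 vinyl and equatorial C5 vinyl (the flipped chair suffers two syn-diaxial pairs), which places C4 axial in the chair transition state. It also needs bond formation at C5 and not at C6, which the 1,6 proximity of C10 and C5 across the ring should favour.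

Step 7
Reactants: 14 cis-fused decalinol
Product: 15 cis-fused Δ6-octalin-3α,10β-diol (4β,5β-dimethyl)
Conditions: HF (48% aq.), MeCN, rt
Reagents that add atoms: none
Why: Fluoride-assisted cleavage of the secondary silyl ether frees the C3 hydroxyl, whose 3α configuration has done its work as a conformational anchor.

Step 8
Reactants: 15 cis-fused Δ6-octalin-3α,10β-diol
Product: 16 10β-hydroxy-4β,5β-dimethyl-Δ6-octalin-3-one
Conditions: Dess–Martin periodinane, NaHCO3, CH2Cl2, rt
Reagents that add atoms: none
Why: Dess–Martin oxidation takes the secondary C3 alcohol to the ketone and leaves the tertiary C10 alcohol untouched; the equatorial C4 methyl is the stable configuration at the new α-centre.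

Step 9
Reactants: 16 10β-hydroxy-4β,5β-dimethyl-Δ6-octalin-3-one
Product: 17 cis-fused Δ6-octalin-3β,10β-diol (4β,5β-dimethyl)
Conditions: LiBH(s-Bu)3 (2.5 equiv), THF, −78 °C; then NaOH, H2O2
Reagents that add atoms: none
Why: In the favoured cis-decalin chair the C5 methyl is axial and blocks the axial trajectory at C3, so the bulky hydride should attack equatorially and give the axial 3β-alcohol, cis to both methyl groups.

Step 10
Reactants: 17 cis-fused Δ6-octalin-3β,10β-diol
Product: 18 3β-acetoxy-10β-hydroxy-4β,5β-dimethyl-Δ6-octalin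
Conditions: Ac2O, DMAP, pyridine, CH2Cl2, rt
Reagents that add atoms: acetic anhydride, CC(=O)OC(C)=O
Why: DMAP-catalysed acylation should acetylate the secondary C3 alcohol selectively over the hindered tertiary ring-fusion alcohol.

Step 11
Reactants: 18 3β-acetoxy-10β-hydroxy-4β,5β-dimethyl-Δ6-octalin
Product: 19 3β-acetoxy-10β-hydroxy-4β,5β-dimethyl-Δ6-octalin-8-one
Conditions: Rh2(cap)4 (cap = caprolactamate, cat.), t-BuOOH (70% aq.), K2CO3, CH2Cl2, rt
Reagents that add atoms: tert-butyl hydroperoxide, CC(C)(C)OO
Why: Dirhodium-catalysed allylic oxidation should convert C8, the only allylic position bearing hydrogen (C5 is quaternary), into the conjugated enone carbonyl.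

Step 12
Reactants: 19 3β-acetoxy-10β-hydroxy-4β,5β-dimethyl-Δ6-octalin-8-one
Product: 20 bis(trimethylsilyl) dienol ether (C8 OSiMe3; C8=C9 and C6=C7; C10 OSiMe3)
Conditions: Me3SiOTf, Et3N, CH2Cl2, −20 to 0 °C
Reagents that add atoms: trimethylsilyl triflate, C[Si](C)(C)OS(=O)(=O)C(F)(F)F
Why: Soft enolisation can only occur towards C9 (the γ-carbon C5 is quaternary) and gives the cross-conjugated silyl dienol ether, while the same reagent caps the tertiary C10 alcohol so that it cannot direct the next oxidation.

Step 13
Reactants: 20 bis(trimethylsilyl) dienol ether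
Product: 23 3β-acetoxy-9α,10β-dihydroxy-4β,5β-dimethyl-Δ6-octalin-8-one, via silyloxy epoxide 21 (not isolated), via bis-silyloxy ketone 22 (not isolated)
Conditions: mCPBA, NaHCO3, CH2Cl2, −20 °C; then 1 M HCl, THF, 0 °C
Reagents that add atoms: mCPBA, OOC(=O)c1cccc(Cl)c1
Why: Rubottom oxidation: the peracid should epoxidise the electron-rich C8=C9 enol ether bond anti to the adjacent C10 OSiMe3 group, silyl migration opens the epoxide to the α-silyloxy ketone, and acid removes both silyl groups, leaving the 9α-hydroxyl trans to the 10β-hydroxyl.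

Step 14
Reactants: 23 3β-acetoxy-9α,10β-dihydroxy-4β,5β-dimethyl-Δ6-octalin-8-one
Product: 24 7-iodo enone (3β-OAc; 9α,10β-diol; C6=C7)
Conditions: I2, pyridine, CH2Cl2, rt
Reagents that add atoms: iodine, II
Why: Johnson α-iodination of the enone should iodinate C7, as it does for 4,4-disubstituted cyclohexenones; the hydroxyls and the acetate are inert.

Step 15
Reactants: 24 7-iodo enone; 25 tributyl(1-ethoxyvinyl)stannane
Product: 27 7-acetyl enone (3β-OAc; 9α,10β-diol), via ethoxyvinyl enone 26 (not isolated)
Conditions: PdCl2(PPh3)2 (cat.), CuI, DMF, 60 °C; then 0.5 M HCl, THF, 0 °C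
Reagents that add atoms: tributyl(1-ethoxyvinyl)stannane (25), CCCC[Sn](CCCC)(CCCC)C(=C)OCC; water, O
Why: Stille coupling attaches a masked acetyl group at C7, and mild acid hydrolysis of the enol ether releases the methyl ketone.

Step 16
Reactants: 27 7-acetyl enone; 28 angelic acid
Product: 30 target CNP0196241.1, (3S,4R,5R,9S,10R) in the skeleton numbering, via mixed anhydride 29 (not isolated)
Conditions: 28, 2,4,6-trichlorobenzoyl chloride, Et3N, toluene, rt; then 27, 70 °C
Reagents that add atoms: angelic acid (28), C/C=C(/C)C(=O)O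
Why: Yamaguchi-type mixed-anhydride esterification without a nucleophilic catalyst should acylate the secondary C9 alcohol (the tertiary C10 alcohol is inert) and keep the Z geometry of the angelate, which is installed last so that it meets neither iodine nor palladium.

**Compound list**

1 | (R)-4-(tert-butyldimethylsilyloxy)cyclohex-2-en-1-one | O=C1C=C[C@H](O[Si](C)(C)C(C)(C)C)CC1 | starting material
2 | (R)-4-(tert-butyldimethylsilyloxy)-2-iodocyclohex-2-en-1-one | O=C1C(I)=C[C@H](O[Si](C)(C)C(C)(C)C)CC1 | intermediate
3 | tetramethyltin | C[Sn](C)(C)C | starting material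
4 | (R)-4-(tert-butyldimethylsilyloxy)-2-methylcyclohex-2-en-1-one | CC1=C[C@H](O[Si](C)(C)C(C)(C)C)CCC1=O | intermediate
5 | lithium enolate (C5=C10; 5-methyl; 4β-methyl; 3α-OTBS) | C[C@H]1[C@H](O[Si](C)(C)C(C)(C)C)CCC(O[Li])=C1C | intermediate (not isolated)
6 | trimethylsilyl enol ether (C5=C10; 5-methyl; 4β-methyl; 3α-OTBS) | C[C@H]1[C@H](O[Si](C)(C)C(C)(C)C)CCC(O[Si](C)(C)C)=C1C | intermediate
7 | vinyl bromide | C=CBr | starting material
8 | tributylstannyl enolate (C5=C10; 5-methyl; 4β-methyl; 3α-OTBS) | C[C@H]1[C@H](O[Si](C)(C)C(C)(C)C)CCC(O[Sn](CCCC)(CCCC)CCCC)=C1C | intermediate (not isolated)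
9 | ring-B ketone (C10 ketone; C5 β-methyl/α-vinyl; 4β-methyl; 3α-OTBS) | C=C[C@]1(C)[C@@H](C)[C@H](O[Si](C)(C)C(C)(C)C)CCC1=O | intermediate
10 | vinylmagnesium bromide | C=C[Mg]Br | starting material
11 | cis-1,2-divinylcyclohexanol (C10 β-OH/α-vinyl; C5 β-methyl/α-vinyl; 4β-methyl; 3α-OTBS) | C=C[C@]1(C)[C@@H](C)[C@H](O[Si](C)(C)C(C)(C)C)CC[C@]1(O)C=C | intermediate
12 | cyclodeca-1,5-dien-1-ol (C9=C10 enol, trans in the ring; C5=C6 cis in the ring; 4-methyl; 3-OTBS) | O/C1=C\CC/C=C(C)\[C@@H](C)[C@H](O[Si](C)(C)C(C)(C)C)CC1 | intermediate (not isolated)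
13 | (Z)-6,7-dimethyl-8-(tert-butyldimethylsilyloxy)cyclodec-5-en-1-one (C10 ketone; Z C5=C6) | O=C1CCC/C=C(C)\[C@@H](C)[C@H](O[Si](C)(C)C(C)(C)C)CC1 | intermediate (not isolated)
14 | cis-fused decalinol (10β-OH; 5β-methyl; 4β-methyl; 3α-OTBS; C6=C7) | C1CC=C[C@]2(C)[C@@H](C)[C@H](O[Si](C)(C)C(C)(C)C)CC[C@]12O | intermediate
15 | cis-fused Δ6-octalin-3α,10β-diol (4β,5β-dimethyl) | C1CC=C[C@]2(C)[C@@H](C)[C@H](O)CC[C@]12O | intermediate
16 | 10β-hydroxy-4β,5β-dimethyl-Δ6-octalin-3-one | C1CC=C[C@]2(C)[C@@H](C)C(=O)CC[C@]12O | intermediate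
17 | cis-fused Δ6-octalin-3β,10β-diol (4β,5β-dimethyl) | C1CC=C[C@]2(C)[C@@H](C)[C@@H](O)CC[C@]12O | intermediate
18 | 3β-acetoxy-10β-hydroxy-4β,5β-dimethyl-Δ6-octalin | C1CC=C[C@]2(C)[C@@H](C)[C@@H](OC(C)=O)CC[C@]12O | intermediate
19 | 3β-acetoxy-10β-hydroxy-4β,5β-dimethyl-Δ6-octalin-8-one | C1C(=O)C=C[C@]2(C)[C@@H](C)[C@@H](OC(C)=O)CC[C@]12O | intermediate
20 | bis(trimethylsilyl) dienol ether (C8 OSiMe3; C8=C9; C6=C7; C10 OSiMe3; 3β-OAc) | C1=C(O[Si](C)(C)C)C=C[C@]2(C)[C@@H](C)[C@@H](OC(C)=O)CC[C@]12O[Si](C)(C)C | intermediate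
21 | 8,9α-epoxide of 20 (C8 OSiMe3; C10 OSiMe3) | O3[C@@H]1[C@@]3(O[Si](C)(C)C)C=C[C@]2(C)[C@@H](C)[C@@H](OC(C)=O)CC[C@]12O[Si](C)(C)C | intermediate (not isolated)
22 | 9α,10β-bis(trimethylsilyloxy) enone (C8 ketone; C6=C7; 3β-OAc) | C[Si](C)(C)O[C@@H]1C(=O)C=C[C@]2(C)[C@@H](C)[C@@H](OC(C)=O)CC[C@]12O[Si](C)(C)C | intermediate (not isolated)
23 | 3β-acetoxy-9α,10β-dihydroxy-4β,5β-dimethyl-Δ6-octalin-8-one | O[C@@H]1C(=O)C=C[C@]2(C)[C@@H](C)[C@@H](OC(C)=O)CC[C@]12O | intermediate
24 | 7-iodo enone (3β-OAc; 9α,10β-diol; C8 ketone; C6=C7) | O[C@@H]1C(=O)C(I)=C[C@]2(C)[C@@H](C)[C@@H](OC(C)=O)CC[C@]12O | intermediate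
25 | tributyl(1-ethoxyvinyl)stannane | CCCC[Sn](CCCC)(CCCC)C(=C)OCC | starting material
26 | 7-(1-ethoxyvinyl) enone (3β-OAc; 9α,10β-diol) | O[C@@H]1C(=O)C(C(=C)OCC)=C[C@]2(C)[C@@H](C)[C@@H](OC(C)=O)CC[C@]12O | intermediate (not isolated)
27 | 7-acetyl enone (3β-OAc; 9α,10β-diol) | O[C@@H]1C(=O)C(C(C)=O)=C[C@]2(C)[C@@H](C)[C@@H](OC(C)=O)CC[C@]12O | intermediate
28 | angelic acid, (Z)-2-methylbut-2-enoic acid | C/C=C(/C)C(=O)O | starting material
29 | angelic 2,4,6-trichlorobenzoic anhydride | C/C=C(/C)C(=O)OC(=O)c1c(Cl)cc(Cl)cc1Cl | intermediate (not isolated)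
30 | CNP0196241.1 (3β-acetoxy-7-acetyl-9α-angeloyloxy-10β-hydroxy-4β,5β-dimethyl-Δ6-octalin-8-one) | C/C=C(/C)C(=O)O[C@@H]1C(=O)C(C(C)=O)=C[C@]2(C)[C@@H](C)[C@@H](OC(C)=O)CC[C@]12O | target

**Step count and risks**

Total step count: 16. Longest linear sequence: 16 steps (from 1).

Steps most likely to fail:

1. Step 6. The sigmatropic shift may leak through the other chair and give the E ring alkene, which would cyclise to the trans-fused C10 epimer. The ketone may also add to C6 with hydrogen transfer from the C5 methyl (a hydroazulenol), or the ene closure may stall because the bond-forming alkene carbon is fully substituted. Fallback: starting from ketone 9, addition of but-3-enylmagnesium bromide (CeCl3, THF, −78 °C), which should enter axially like the vinyl reagent, would give the but-3-enyl carbinol F1. Ring-closing metathesis of F1 with the second-generation Grubbs catalyst (CH2Cl2, 40 °C) between the C5 vinyl group and the butenyl terminus would close ring A as the C6=C7 cyclohexene and rejoin the route at 14.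

2. Step 4. Transmetalation and reductive elimination at the tetrasubstituted, β-branched enolate carbon may be slow, β-hydride elimination may return the enone, and the 1,3-related silyloxy group may erode the facial selectivity. Fallback: starting from silyl enol ether 6, MeLi (THF, 0 °C) regenerates lithium enolate 5, whose aldol addition to (phenylseleno)acetaldehyde at −78 °C would give the β-hydroxy selenide F2. Treatment of F2 with MeSO2Cl and Et3N (CH2Cl2, 0 °C) eliminates the selenide and the hydroxyl to unveil the vinyl group and rejoins the route at 9.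

3. Step 13. Facial selectivity of the epoxidation at C9 may be poor or reversed if ring A adopts the half-chair in which ring B, not the C10 OSiMe3 group, shields the α face; the tertiary allylic silyl ether may also ionise during step 12. Fallback: starting from dienol ether 20, N-bromosuccinimide (THF, −78 °C) would place bromine on the same face the peracid prefers and give the 9β-bromo enone F3. SN2 displacement of F3 with CsO2CH (DMF, rt) inverts C9 to the 9α-formate F4, and KHCO3 in MeOH followed by dilute HCl removes the formyl and silyl groups and rejoins the route at 23.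

**Further compounds**

F1 | step 6 | but-3-enyl carbinol (C10 β-OH/α-but-3-enyl; C5 β-methyl/α-vinyl; 4β-methyl; 3α-OTBS) | C=C[C@]1(C)[C@@H](C)[C@H](O[Si](C)(C)C(C)(C)C)CC[C@]1(O)CCC=C
F2 | step 4 | β-hydroxy selenide (C5 β-methyl/α-[1-hydroxy-2-(phenylseleno)ethyl]; carbinol epimers; C10 ketone; 4β-methyl; 3α-OTBS) | OC(C[Se]c1ccccc1)[C@]1(C)[C@@H](C)[C@H](O[Si](C)(C)C(C)(C)C)CCC1=O
F3 | step 13 | 9β-bromo enone (C8 ketone; C6=C7; C10 OSiMe3; 3β-OAc) | Br[C@H]1C(=O)C=C[C@]2(C)[C@@H](C)[C@@H](OC(C)=O)CC[C@]12O[Si](C)(C)C
F4 | step 13 | 9α-formyloxy enone (C8 ketone; C6=C7; C10 OSiMe3; 3β-OAc) | O=CO[C@@H]1C(=O)C=C[C@]2(C)[C@@H](C)[C@@H](OC(C)=O)CC[C@]12O[Si](C)(C)C
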